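The route rests on cutting the CH2–CHOH unit (C3–C2, carotane numbering) out of cyclopentane ring A. The oxygens on C4, C2 and C10 are 1,3-related along C4–C3–C2–C1–C10. This is a double aldol pattern with acetaldehyde at its centre. The key step is a formal [3+2] annulation. A vinyl ether adds through its CH2 to the silyl-activated C4 isopropyl ketone, and the resulting oxocarbenium ion is captured by C1 of a C10 silyl dienol ether. One operation closes ring A and sets quaternary C1, tertiary carbinol C4 and C2. The precursor is a monocyclic cycloheptadiene (ring B) whose only stereocentres, C5 and C6, steer all others.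

Key step: step 9

Remark on numbering and one assumption:
- Carotane numbering is used throughout. C1 is the quaternary ring-fusion carbon with the angular methyl group, C2 is CH(OH), C3 is CH2, C4 is C(OH)(isopropyl) and C5 is the ring-fusion CH.
- C6 is CH(O-acyl), C7 is CH2, C8 (C–CH3) and C9 (CH) are the epoxide carbons, and C10 is CH(O-acyl) next to C1.
- Ring A is the cyclopentane C1–C5. Ring B is the cycloheptane C1, C5–C10.
- β is the face of the angular methyl group and α the opposite face.
- It is assumed that monomeric ethyl glyoxylate is freed by distillation from its commercial toluene solution.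

Step 1
Reactants: 1 ethyl glyoxylate; 2 isobutene (2-methylpropene)
Product: 3 ethyl (S)-2-hydroxy-4-methylpent-4-enoate
Conditions: (S)-BINOL (10 mol %), TiCl2(OiPr)2 (10 mol %), 4 Å MS, CH2Cl2, −30 °C
Reagents that add atoms: none
Why: Asymmetric carbonyl-ene (glyoxylate-ene) reaction under chiral titanium–BINOLate Lewis-acid catalysis; the six-membered ene transition state on the (S)-BINOL complex exposes one aldehyde face, so that the future C6 should be set as S.

Step 2
Reactants: 3 ethyl (S)-2-hydroxy-4-methylpent-4-enoate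
Product: 4 ethyl (S)-2-(tert-butyldimethylsilyloxy)-4-methylpent-4-enoate
Conditions: TBSCl, imidazole, DMF, rt
Reagents that add atoms: tert-butyldimethylsilyl chloride, CC(C)(C)[Si](C)(C)Cl
Why: Imidazole-mediated O-silylation of a secondary alcohol, which touches no stereocentre and installs the bulky group that later shields the β face next to C5.

Step 3
Reactants: 4 ethyl (S)-2-(tert-butyldimethylsilyloxy)-4-methylpent-4-enoate
Product: 5 (S)-2-(tert-butyldimethylsilyloxy)-4-methylpent-4-enal
Conditions: i-Bu2AlH (1.1 equiv), CH2Cl2, −78 °C; Rochelle salt work-up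
Reagents that add atoms: none
Why: Partial ester reduction; the tetrahedral aluminium hemiacetal is stable at −78 °C and collapses to the aldehyde only on work-up, and the α-silyloxy aldehyde is used at once so that C6 is not epimerised.

Step 4
Reactants: 5 (S)-2-(tert-butyldimethylsilyloxy)-4-methylpent-4-enal; 6 ethyl 2-[bis(2,2,2-trifluoroethoxy)phosphoryl]propanoate
Product: 7 ethyl (2Z,4S)-4-(tert-butyldimethylsilyloxy)-2,6-dimethylhepta-2,6-dienoate
Conditions: KN(SiMe3)2, 18-crown-6, THF, −78 °C
Reagents that add atoms: none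
Why: Still–Gennari modification of the Horner–Wadsworth–Emmons olefination; fast irreversible elimination from the kinetic adduct of the trifluoroethyl phosphonate should give the Z-trisubstituted enoate, the geometry that ring B needs at C1=C5.

Step 5
Reactants: 7 ethyl (2Z,4S)-4-(tert-butyldimethylsilyloxy)-2,6-dimethylhepta-2,6-dienoate; 8 vinylmagnesium bromide
Product: 10 (4Z,6S)-6-(tert-butyldimethylsilyloxy)-4,8-dimethylnona-1,4,8-trien-3-one, via Weinreb amide 9 (not isolated)
Conditions: MeNH(OMe)·HCl, iPrMgCl, THF, −20 °C; then 8, 0 °C; inverse quench into cold 1 M HCl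
Reagents that add atoms: N,O-dimethylhydroxylamine hydrochloride, CNOC.Cl (its atoms stay only in 9)
Why: Weinreb ketone synthesis run in one pot; the magnesium amide turns the ester into amide 9, whose chelated tetrahedral adduct of 8 survives until the acidic inverse quench, which prevents over-addition and aza-Michael addition while olefin geometry and C6 stay untouched.

Step 6
Reactants: 10 (4Z,6S)-6-(tert-butyldimethylsilyloxy)-4,8-dimethylnona-1,4,8-trien-3-one
Product: 11 (S)-4-(tert-butyldimethylsilyloxy)-2,6-dimethylcyclohepta-2,6-dien-1-one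
Conditions: second-generation Hoveyda–Grubbs catalyst (5 mol %), toluene (0.005 M), 80 °C
Reagents that add atoms: none
Why: Ring-closing metathesis between the vinyl ketone and the 1,1-disubstituted olefin; the Z-olefin holds both termini close, only the seven-membered ring B can form, and loss of ethylene drives closure of the C8=C9 bond.

Step 7
Reactants: 11 (S)-4-(tert-butyldimethylsilyloxy)-2,6-dimethylcyclohepta-2,6-dien-1-one; 12 diisopropylzinc; 13 carbon monoxide
Product: 14 1-[(1S,7S)-7-(tert-butyldimethylsilyloxy)-2,5-dimethyl-3-(trimethylsilyloxy)cyclohepta-2,4-dien-1-yl]-2-methylpropan-1-one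
Conditions: 12 (1.5 equiv), CO (1 atm), Me3SiCl, LiCl, Pd(PPh3)4 (5 mol %), THF, 0 °C to rt; pentane and cold NaHCO3 work-up, no chromatography on acidic silica
Reagents that add atoms: chlorotrimethylsilane, C[Si](C)(C)Cl
Why: Palladium-catalysed carbonylative conjugate addition of a dialkylzinc; zerovalent palladium and Me3SiCl convert the less substituted enone (C1=C5, not the β,β-disubstituted C8=C9) into a 1-siloxy-π-allyl complex on the face anti to the OTBS group, and transmetalation, CO insertion and reductive elimination place the isobutyryl group on C5 trans to O6 and leave the C10 enol silane regiospecifically.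

Step 8
Reactants: 15 4-methoxybenzyl alcohol; 16 ethyl vinyl ether
Product: 17 4-methoxybenzyl vinyl ether
Conditions: 16 (solvent), Pd(OAc)2 (2 mol %), 1,10-phenanthroline (2 mol %), rt
Reagents that add atoms: none
Why: Palladium-catalysed transfer vinylation (transetherification) of a primary alcohol, an equilibrium that the large excess of ethyl vinyl ether pushes to the product.

Step 9
Reactants: 14 1-[(1S,7S)-7-(tert-butyldimethylsilyloxy)-2,5-dimethyl-3-(trimethylsilyloxy)cyclohepta-2,4-dien-1-yl]-2-methylpropan-1-one; 17 4-methoxybenzyl vinyl ether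
Product: 19 6β-(tert-butyldimethylsilyloxy)-2β-(4-methoxybenzyloxy)-4α-(trimethylsilyloxy)-5βH-carot-8-en-10-one, via oxocarbenium ion 18 (not isolated)
Conditions: Me3SiNTf2 (10 mol %), 2,6-di-tert-butylpyridine (5 mol %), CH2Cl2, −78 °C, 17 (1.5 equiv) added over 1 h; Et3N quench
Reagents that add atoms: none
Why: Proposed new method: Me3SiNTf2 silylates the only carbonyl group of 14 (the C4 ketone), the CH2 terminus of 17 adds to this siloxycarbenium ion (C3–C4 bond), and the O-PMB oxocarbenium ion 18 is captured at once by C1 of the C10 silyl dienol ether (C2–C1 bond), which releases Me3Si+ for the next turnover, so that the silyl group of the enol ether ends on O4. The closest known reaction types are the Lewis-acid-mediated formal [3+2] cycloaddition of 2-alkoxycyclopropyl ketones with enol ethers (14 is the ring-opened equivalent of such a donor–acceptor cyclopropane) and Mukaiyama aldol cascades of acetaldehyde enol ethers; new is the open γ-keto enol silane as the three-carbon partner. The only ring closed is cyclopentane ring A, in a 5-(enolexo)-exo-trig closure. At C4, Felkin–Anh attack anti to the bulky C6(OTBS) branch on C5 should put O4 α and the isopropyl group β; at C1, the three-atom tether that hangs from the α face of C5 can reach only the α face of the planar enol carbon, so the fusion is cis and the methyl group β; at C2, the OPMB group turns away from the siloxy-bearing C10 towards the small methyl group and the convex face, that is β. The step needs three selectivities: ketone over enone, secured because C10 stays masked as the nucleophile until the last bond is made; ring closure over vinyl ether oligomerisation, secured by slow addition of 17 and the hindered pyridine as proton trap; and C- over O-capture, secured because the O-cyclised bridged enol ether would be an anti-Bredt olefin.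

Step 10
Reactants: 19 6β-(tert-butyldimethylsilyloxy)-2β-(4-methoxybenzyloxy)-4α-(trimethylsilyloxy)-5βH-carot-8-en-10-one
Product: 20 6β-(tert-butyldimethylsilyloxy)-2β-(4-methoxybenzyloxy)-4α-(trimethylsilyloxy)-5βH-carot-8-en-10α-ol
Conditions: NaBH4, CeCl3·7H2O, MeOH, −78 to −40 °C
Reagents that add atoms: none
Why: Luche reduction (cerium-assisted 1,2-reduction of the enone); hydride should arrive from the convex β face because ring A and the 4α-silyloxy group block the α face, which sets C10 as the α-alcohol.

Step 11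
Reactants: 20 6β-(tert-butyldimethylsilyloxy)-2β-(4-methoxybenzyloxy)-4α-(trimethylsilyloxy)-5βH-carot-8-en-10α-ol
Product: 21 8α,9α-epoxy-6β-(tert-butyldimethylsilyloxy)-2β-(4-methoxybenzyloxy)-4α-(trimethylsilyloxy)-5βH-carotan-10α-ol
Conditions: VO(acac)2 (5 mol %), t-BuOOH (decane), CH2Cl2, 0 °C
Reagents that add atoms: tert-butyl hydroperoxide, CC(C)(C)OO
Why: Vanadium-catalysed hydroxyl-directed epoxidation of a cyclic allylic alcohol; the vanadium alkoxide of the 10α-hydroxyl group delivers the peroxide oxygen to the same α face of C8=C9 against the steric bias, which sets C8 and C9, while O6 is still silylated and cannot direct to the β face.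

Step 12
Reactants: 21 8α,9α-epoxy-6β-(tert-butyldimethylsilyloxy)-2β-(4-methoxybenzyloxy)-4α-(trimethylsilyloxy)-5βH-carotan-10α-ol
Product: 22 8α,9α-epoxy-2β-(4-methoxybenzyloxy)-5βH-carotane-4α,6β,10α-triol
Conditions: Bu4NF, THF, 0 °C to rt
Reagents that add atoms: none
Why: Fluoride-induced desilylation driven by Si–F bond formation removes both silyl groups and leaves the PMB ether; the cis epoxy alcohol cannot undergo Payne rearrangement because O10 cannot reach the rear side of the C9–O bond.

Step 13
Reactants: 22 8α,9α-epoxy-2β-(4-methoxybenzyloxy)-5βH-carotane-4α,6β,10α-triol; 23 tigloyl chloride [(E)-2-methylbut-2-enoyl chloride]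
Product: 24 8α,9α-epoxy-4α-hydroxy-2β-(4-methoxybenzyloxy)-5βH-carotane-6β,10α-diyl bis[(E)-2-methylbut-2-enoate]
Conditions: 23 (6 equiv), DMAP, pyridine, CH2Cl2, 0 to 40 °C
Reagents that add atoms: none
Why: DMAP-catalysed acylation via the N-acylpyridinium salt esterifies both secondary alcohols, the tertiary isopropyl-flanked 4α-hydroxyl group stays free, and pyridine instead of a trialkylamine avoids vinylketene formation and deconjugation of the tiglate.

Step 14
Reactants: 24 8α,9α-epoxy-4α-hydroxy-2β-(4-methoxybenzyloxy)-5βH-carotane-6β,10α-diyl bis[(E)-2-methylbut-2-enoate]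
Product: 25 8α,9α-epoxy-2β,4α-dihydroxy-5βH-carotane-6β,10α-diyl bis[(E)-2-methylbut-2-enoate] (CNP0265715.1)
Conditions: DDQ, CH2Cl2/pH 7 phosphate buffer, 0 °C
Reagents that add atoms: none
Why: Oxidative cleavage of the 4-methoxybenzyl ether; hydride abstraction by DDQ gives a stabilised benzylic oxocarbenium ion that water hydrolyses, under neutral conditions that leave tiglates, epoxide and alcohols untouched.

Compound list
1 | ethyl glyoxylate | CCOC(=O)C=O | starting material
2 | isobutene | CC(C)=C | starting material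
3 | ethyl (S)-2-hydroxy-4-methylpent-4-enoate | CCOC(=O)[C@@H](O)CC(C)=C | intermediate
4 | ethyl (S)-2-(tert-butyldimethylsilyloxy)-4-methylpent-4-enoate | CCOC(=O)[C@@H](O[Si](C)(C)C(C)(C)C)CC(C)=C | intermediate
5 | (S)-2-(tert-butyldimethylsilyloxy)-4-methylpent-4-enal | O=C[C@@H](O[Si](C)(C)C(C)(C)C)CC(C)=C | intermediate
6 | ethyl 2-[bis(2,2,2-trifluoroethoxy)phosphoryl]propanoate | CCOC(=O)C(C)P(=O)(OCC(F)(F)F)OCC(F)(F)F | starting material
7 | ethyl (2Z,4S)-4-(tert-butyldimethylsilyloxy)-2,6-dimethylhepta-2,6-dienoate | CCOC(=O)/C(C)=C\[C@@H](O[Si](C)(C)C(C)(C)C)CC(C)=C | intermediate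
8 | vinylmagnesium bromide | C=C[Mg]Br | starting material
9 | (2Z,4S)-4-(tert-butyldimethylsilyloxy)-N-methoxy-N,2,6-trimethylhepta-2,6-dienamide (Weinreb amide, not isolated) | CON(C)C(=O)/C(C)=C\[C@@H](O[Si](C)(C)C(C)(C)C)CC(C)=C | intermediate
10 | (4Z,6S)-6-(tert-butyldimethylsilyloxy)-4,8-dimethylnona-1,4,8-trien-3-one | C=CC(=O)/C(C)=C\[C@@H](O[Si](C)(C)C(C)(C)C)CC(C)=C | intermediate
11 | (S)-4-(tert-butyldimethylsilyloxy)-2,6-dimethylcyclohepta-2,6-dien-1-one | CC(C)(C)[Si](C)(C)O[C@H]1CC(C)=CC(=O)C(C)=C1 | intermediate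
12 | diisopropylzinc | CC(C)[Zn]C(C)C | starting material
13 | carbon monoxide | [C-]#[O+] | starting material
14 | 1-[(1S,7S)-7-(tert-butyldimethylsilyloxy)-2,5-dimethyl-3-(trimethylsilyloxy)cyclohepta-2,4-dien-1-yl]-2-methylpropan-1-one | CC(C)(C)[Si](C)(C)O[C@H]1CC(C)=CC(O[Si](C)(C)C)=C(C)[C@@H]1C(=O)C(C)C | intermediate
15 | 4-methoxybenzyl alcohol | COc1ccc(CO)cc1 | starting material
16 | ethyl vinyl ether | C=COCC | starting material
17 | 4-methoxybenzyl vinyl ether | C=COCc1ccc(OC)cc1 | intermediate
18 | O-(4-methoxybenzyl) oxocarbenium ion at C2 after formation of C3–C4, bistriflimide salt (not isolated) | CC(C)(C)[Si](C)(C)O[C@H]1CC(C)=CC(O[Si](C)(C)C)=C(C)[C@@H]1[C@](O[Si](C)(C)C)(C(C)C)CC=[O+]Cc3ccc(OC)cc3.O=S(=O)([N-]S(=O)(=O)C(F)(F)F)C(F)(F)F | intermediate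
19 | 6β-(tert-butyldimethylsilyloxy)-2β-(4-methoxybenzyloxy)-4α-(trimethylsilyloxy)-5βH-carot-8-en-10-one | CC(C)(C)[Si](C)(C)O[C@H]1CC(C)=CC(=O)[C@@]2(C)[C@@H]1[C@](O[Si](C)(C)C)(C(C)C)C[C@@H]2OCc3ccc(OC)cc3 | intermediate
20 | 6β-(tert-butyldimethylsilyloxy)-2β-(4-methoxybenzyloxy)-4α-(trimethylsilyloxy)-5βH-carot-8-en-10α-ol | CC(C)(C)[Si](C)(C)O[C@H]1CC(C)=C[C@H](O)[C@@]2(C)[C@@H]1[C@](O[Si](C)(C)C)(C(C)C)C[C@@H]2OCc3ccc(OC)cc3 | intermediate
21 | 8α,9α-epoxy-6β-(tert-butyldimethylsilyloxy)-2β-(4-methoxybenzyloxy)-4α-(trimethylsilyloxy)-5βH-carotan-10α-ol | CC(C)(C)[Si](C)(C)O[C@H]1C[C@]2(C)O[C@@H]2[C@H](O)[C@@]2(C)[C@@H]1[C@](O[Si](C)(C)C)(C(C)C)C[C@@H]2OCc3ccc(OC)cc3 | intermediate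
22 | 8α,9α-epoxy-2β-(4-methoxybenzyloxy)-5βH-carotane-4α,6β,10α-triol | O[C@H]1C[C@]2(C)O[C@@H]2[C@H](O)[C@@]2(C)[C@@H]1[C@](O)(C(C)C)C[C@@H]2OCc3ccc(OC)cc3 | intermediate
23 | tigloyl chloride | C/C=C(\C)C(=O)Cl | starting material
24 | 8α,9α-epoxy-4α-hydroxy-2β-(4-methoxybenzyloxy)-5βH-carotane-6β,10α-diyl bis[(E)-2-methylbut-2-enoate] | C/C=C(\C)C(=O)O[C@H]1C[C@]2(C)O[C@@H]2[C@H](OC(=O)/C(C)=C/C)[C@@]2(C)[C@@H]1[C@](O)(C(C)C)C[C@@H]2OCc3ccc(OC)cc3 | intermediate
25 | CNP0265715.1, (1S,2S,4R,5S,6S,8S,9R,10R)-8,9-epoxy-2,4-dihydroxycarotane-6,10-diyl bis[(E)-2-methylbut-2-enoate] | C/C=C(\C)C(=O)O[C@H]1C[C@]2(C)O[C@@H]2[C@H](OC(=O)/C(C)=C/C)[C@@]2(C)[C@@H]1[C@](O)(C(C)C)C[C@@H]2O | target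

Total steps: 14. Longest linear sequence: 13 (steps 1–7 and 9–14; step 8 is a side branch).

Steps most likely to fail

1. Step 9 (key step). Addition of the vinyl ether to the hindered, doubly α-branched ketone may be outrun by cationic oligomerisation of 17 or by protodesilylation of the enol silane. Facial selectivity at C4 may also be poor. The fallback is stepwise, uses known chemistry and takes another C2 synthon at the ester level. It sets out from 14.
   - The lithium enolate of ethyl acetate (LiN(iPr)2, THF, −78 °C, CeCl3 if needed) is added to the C4 ketone, and the aldolate is trapped with Me3SiCl to give the β-silyloxy ester F1.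
   - i-Bu2AlH at −78 °C gives the β-silyloxy aldehyde F2.
   - BF3·OEt2 in CH2Cl2 at −78 °C closes ring A by an intramolecular Mukaiyama aldol reaction to the 2β-hydroxy ketone F3.
   - 4-Methoxybenzyl trichloroacetimidate with catalytic La(OTf)3 then protects O2, and the route is rejoined at 19.

2. Step 7. Isomerisation or β-hydride elimination of the isopropyl–palladium species before CO insertion, direct transfer of isopropyl without CO, or hydrolysis of the enol silane on isolation may erode the product. The fallback changes from a polar organometallic to a radical acylation. It sets out from 11.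
   - Isobutyraldehyde with (Bu4N)4W10O32 (2 mol %) in MeCN under 390 nm light generates the isobutyryl radical. It adds to C5 anti to the OTBS group and gives the 1,4-diketone F4 as C1 epimers.
   - Soft enolisation with Me3SiOTf and Et3N in CH2Cl2 at 0 °C should engage the more Lewis-basic, less hindered enone carbonyl at its α′ position. The route is rejoined at 14.

3. Step 6. Sequestration of the catalyst by the electron-poor cross-conjugated trienone, intermolecular metathesis of the vinyl ketone, or loss of silanol towards a tropone at 80 °C may defeat ring closure. The fallback closes the ring at the alcohol oxidation level. It sets out from 7.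
   - i-Bu2AlH (2.2 equiv) gives the Z-allylic alcohol F5.
   - MnO2 gives the Z-enal F6.
   - Vinylmagnesium bromide gives the bis-allylic alcohol F7 as carbinol epimers.
   - Second-generation Grubbs catalyst in CH2Cl2 at reflux closes the electron-richer diene to the cycloheptadienol F8.
   - MnO2 or Dess–Martin periodinane oxidises it, and the route is rejoined at 11.

Further compounds
F1 | step 9 | ethyl 3-[(1S,7S)-7-(tert-butyldimethylsilyloxy)-2,5-dimethyl-3-(trimethylsilyloxy)cyclohepta-2,4-dien-1-yl]-4-methyl-3-(trimethylsilyloxy)pentanoate, C4 configured as in 19 | CC(C)(C)[Si](C)(C)O[C@H]1CC(C)=CC(O[Si](C)(C)C)=C(C)[C@@H]1[C@](O[Si](C)(C)C)(C(C)C)CC(=O)OCC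
F2 | step 9 | 3-[(1S,7S)-7-(tert-butyldimethylsilyloxy)-2,5-dimethyl-3-(trimethylsilyloxy)cyclohepta-2,4-dien-1-yl]-4-methyl-3-(trimethylsilyloxy)pentanal | CC(C)(C)[Si](C)(C)O[C@H]1CC(C)=CC(O[Si](C)(C)C)=C(C)[C@@H]1[C@](O[Si](C)(C)C)(C(C)C)CC=O
F3 | step 9 | 6β-(tert-butyldimethylsilyloxy)-2β-hydroxy-4α-(trimethylsilyloxy)-5βH-carot-8-en-10-one | CC(C)(C)[Si](C)(C)O[C@H]1CC(C)=CC(=O)[C@@]2(C)[C@@H]1[C@](O[Si](C)(C)C)(C(C)C)C[C@@H]2O
F4 | step 7 | (5S,6S)-5-(tert-butyldimethylsilyloxy)-6-isobutyryl-3,7-dimethylcyclohept-2-en-1-one, C7 epimers | CC(C)(C)[Si](C)(C)O[C@H]1CC(C)=CC(=O)C(C)[C@@H]1C(=O)C(C)C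
F5 | step 6 | (2Z,4S)-4-(tert-butyldimethylsilyloxy)-2,6-dimethylhepta-2,6-dien-1-ol | OC/C(C)=C\[C@@H](O[Si](C)(C)C(C)(C)C)CC(C)=C
F6 | step 6 | (2Z,4S)-4-(tert-butyldimethylsilyloxy)-2,6-dimethylhepta-2,6-dienal | O=C/C(C)=C\[C@@H](O[Si](C)(C)C(C)(C)C)CC(C)=C
F7 | step 6 | (4Z,6S)-6-(tert-butyldimethylsilyloxy)-4,8-dimethylnona-1,4,8-trien-3-ol, carbinol epimers | C=CC(O)/C(C)=C\[C@@H](O[Si](C)(C)C(C)(C)C)CC(C)=C
F8 | step 6 | (4S)-4-(tert-butyldimethylsilyloxy)-2,6-dimethylcyclohepta-2,6-dien-1-ol, carbinol epimers | CC(C)(C)[Si](C)(C)O[C@H]1CC(C)=CC(O)C(C)=C1
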